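**Plan**

- Ring numbering used here: C1 (C=O), C2 (carries the isobutyryl group), C3 (enol C–OH), C4 (carbinol with one prenyl), C5 (C=O), C6 (gem-diprenyl carbon).
- Retrosynthesis cuts C4–C5 and C2–C3 together. C3–C4 with its two oxygens is an α-hydroxy acid unit (C3 carboxyl carbon, C4 α-carbon). C5–C6–C1–C2–C(O)iPr is a 2,2-diprenyl-3,5-dioxoacyl chain, stored as its enol lactone, 6-isopropyl-3,3-diprenyl-2H-pyran-2,4(3H)-dione.
- Enabling feature: the lactone oxygen of the pyrandione is the leaving group of the first acylation (C4–C5) and, once expelled, is the diketonate whose carbon closes C2–C3 onto the carboxyl carbon. The α-hydroxy acid is carried as a 2-tert-butyl-1,3-dioxolan-4-one, a temporary ring that is lost in the same operation.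
- Forward: the pyrandione is built in 3 steps from a dioxinone, isobutyryl chloride and prenyl acetate; the dioxolanone in 3 steps from L-allylglycine; their union forms the only carbocycle and gives the target directly.
- Stereochemistry: the single stereocenter (C4, S) comes from L-allylglycine by self-regeneration of stereocenters. The (S) α-carbon sets the acetal carbon, is erased on enolization, and is rebuilt with the acyl group entering anti to tert-butyl.

Key step: step 7

Remark: the target is a β-triketone drawn as one enol tautomer; the route delivers the tautomeric mixture and the (S) descriptor refers to the drawn form.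

**Step 1**
Reactants: 1 2,2,6-trimethyl-4H-1,3-dioxin-4-one; 2 isobutyryl chloride (2-methylpropanoyl chloride)
Product: 3 2,2-dimethyl-6-(3-methyl-2-oxobutyl)-4H-1,3-dioxin-4-one
Conditions: LiN(SiMe3)2 (2.1 equiv), THF, –78 °C; then 2, –78 °C; cold aq HCl quench
Reagents that add atoms: none
Why: Vinylogous Claisen acylation, in which the lithium dienolate of 1 is acylated at the γ-methyl carbon by the acid chloride and the second equivalent of base takes up the more acidic product; no stereocenter is formed.

**Step 2**
Reactants: 3 2,2-dimethyl-6-(3-methyl-2-oxobutyl)-4H-1,3-dioxin-4-one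
Product: 5 4-hydroxy-6-isopropyl-2H-pyran-2-one, via acylketene 4 (not isolated)
Conditions: toluene, 110 °C
Reagents that add atoms: none
Why: Thermal retro-hetero-Diels–Alder loss of acetone gives acylketene 4, whose ketene carbon is captured by the enol oxygen of the side-chain ketone in a six-membered lactonization to the 4-hydroxy-2-pyrone; no stereocenter is formed.

**Step 3**
Reactants: 5 4-hydroxy-6-isopropyl-2H-pyran-2-one; 6 prenyl acetate (3-methylbut-2-en-1-yl acetate, 2.5 equiv)
Product: 7 6-isopropyl-3,3-bis(3-methylbut-2-en-1-yl)-2H-pyran-2,4(3H)-dione
Conditions: Pd(PPh3)4 (5 mol %), Et3N, THF, 60 °C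
Reagents that add atoms: none
Why: Double Tsuji–Trost allylation, in which the soft 4-hydroxypyrone anion attacks the π-prenyl complex (formed from zerovalent palladium and 6) at its unsubstituted terminus, O-prenyl ethers re-ionize under the catalyst and funnel to carbon, and the second prenylation at C3 gives the non-aromatic 2,4-dione; C3 carries two identical groups, so no stereocenter arises.

**Step 4**
Reactants: 8 L-allylglycine ((S)-2-aminopent-4-enoic acid)
Product: 9 (S)-2-hydroxypent-4-enoic acid
Conditions: NaNO2, 1 M aq H2SO4, 0 °C to rt
Reagents that add atoms: water, O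
Why: Diazotization of the α-amino acid should proceed with overall retention by double inversion through the α-lactone, so the (S) configuration of 8 is kept in 9.

**Step 5**
Reactants: 9 (S)-2-hydroxypent-4-enoic acid; 10 pivalaldehyde (2,2-dimethylpropanal)
Product: 11 (2S,5S)-5-allyl-2-tert-butyl-1,3-dioxolan-4-one (cis)
Conditions: TsOH·H2O (cat.), H2SO4 (cat.), pentane, reflux, Dean–Stark; cis isomer separated by chromatography
Reagents that add atoms: none
Why: Acid-catalysed acetalization to a Seebach dioxolanone under thermodynamic control should favor the cis isomer, so the new acetal stereocenter (2S) is set by the existing (5S) center; only this isomer is carried on, because the acetal carbon alone bears the chirality after enolization.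

**Step 6**
Reactants: 11 (2S,5S)-5-allyl-2-tert-butyl-1,3-dioxolan-4-one; 12 2-methyl-2-butene
Product: 13 (2S,5S)-2-tert-butyl-5-(3-methylbut-2-en-1-yl)-1,3-dioxolan-4-one
Conditions: second-generation Grubbs catalyst RuCl2(=CHPh)(PCy3)(H2IMes) (3 mol %), 2-methyl-2-butene/CH2Cl2, 40 °C
Reagents that add atoms: none
Why: Olefin cross metathesis in which 2-methyl-2-butene delivers the isopropylidene unit to the terminal alkene (allyl to prenyl) with release of propene; neither stereocenter is touched under the neutral conditions.

**Step 7**
Reactants: 13 (2S,5S)-2-tert-butyl-5-(3-methylbut-2-en-1-yl)-1,3-dioxolan-4-one (1.5 equiv); 7 6-isopropyl-3,3-bis(3-methylbut-2-en-1-yl)-2H-pyran-2,4(3H)-dione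
Product: 16 (4S)-3,4-dihydroxy-2-(2-methylpropanoyl)-4,6,6-tris(3-methylbut-2-en-1-yl)cyclohex-2-ene-1,5-dione (4-hydroxycolupulone), via lithium dioxolanone enolate 14 (not isolated), via ring-opened lithium diketonate 15 (not isolated)
Conditions: LiN(iPr)2 (1.5 equiv), THF, –78 °C; then 7 in THF, –78 to 0 °C; cold aq HCl to pH 3
Reagents that add atoms: none
Why: Proposed new method: the planar lithium enolate 14, whose only stereogenic element is the acetal carbon, should attack the enol-lactone carbonyl C2 of 7 (an activated acyl donor) through its C5, the tetrahedral intermediate expelling the ring oxygen as the 1,3-diketonate 15, whose central carbon then attacks the dioxolanone carbonyl and expels the hemiacetal alkoxide, which sheds pivalaldehyde to leave the lithium triketonate of 16. The closest known reaction types are the C–C bond formations of Seebach dioxolanone enolates (self-regeneration of stereocenters), Claisen attack of enolates on a dioxolanone carbonyl with loss of the acetal aldehyde (tetronic acid syntheses), and carbanion-induced ring transformations of 2-pyranones; their merger into one anionic [4+2] annulation on a 3,3-disubstituted pyran-2,4-dione is not precedented. The six-membered carbocycle is closed by a 6-exo-trig Dieckmann-type C-acylation after the intermolecular acyl transfer. The single new stereocenter (C4 of 16) is set in the first bond formation by the tert-butyl group on the acetal carbon, which blocks its own face so that the acyl carbon enters anti to it and takes the place of the former hydrogen, giving (S). The step needs attack at the lactone carbonyl instead of conjugate addition at C6 or addition to the C4 ketone, and C- instead of O-acylation in both events; the hard lithium enolate, the isopropyl group shielding C6, the reversibility of ketone addition against the irreversible ring opening, and the lithium-chelated diketonate that ends in the strongly acidic triketone are expected to secure this.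

**Compound list**

1 | 2,2,6-trimethyl-4H-1,3-dioxin-4-one | CC1=CC(=O)OC(C)(C)O1 | starting material
2 | isobutyryl chloride | CC(C)C(Cl)=O | starting material
3 | 2,2-dimethyl-6-(3-methyl-2-oxobutyl)-4H-1,3-dioxin-4-one | CC(C)C(=O)CC1=CC(=O)OC(C)(C)O1 | intermediate
4 | 6-methyl-3,5-dioxohept-1-en-1-one (acylketene) | CC(C)C(=O)CC(=O)C=C=O | intermediate
5 | 4-hydroxy-6-isopropyl-2H-pyran-2-one | CC(C)C1=CC(O)=CC(=O)O1 | intermediate
6 | prenyl acetate (3-methylbut-2-en-1-yl acetate) | CC(=O)OCC=C(C)C | starting material
7 | 6-isopropyl-3,3-bis(3-methylbut-2-en-1-yl)-2H-pyran-2,4(3H)-dione | CC(C)C1=CC(=O)C(CC=C(C)C)(CC=C(C)C)C(=O)O1 | intermediate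
8 | L-allylglycine, (S)-2-aminopent-4-enoic acid | N[C@@H](CC=C)C(O)=O | starting material
9 | (S)-2-hydroxypent-4-enoic acid | O[C@@H](CC=C)C(O)=O | intermediate
10 | pivalaldehyde | CC(C)(C)C=O | starting material
11 | (2S,5S)-5-allyl-2-tert-butyl-1,3-dioxolan-4-one | O=C1O[C@@H](C(C)(C)C)O[C@H]1CC=C | intermediate
12 | 2-methyl-2-butene | CC=C(C)C | starting material
13 | (2S,5S)-2-tert-butyl-5-(3-methylbut-2-en-1-yl)-1,3-dioxolan-4-one | O=C1O[C@@H](C(C)(C)C)O[C@H]1CC=C(C)C | intermediate
14 | lithium (2S)-2-tert-butyl-5-(3-methylbut-2-en-1-yl)-1,3-dioxol-4-olate | [Li+].[O-]C1=C(CC=C(C)C)O[C@H](C(C)(C)C)O1 | intermediate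
15 | lithium (Z)-enolate of (2S,5R)-2-tert-butyl-5-[6-methyl-2,2-bis(3-methylbut-2-en-1-yl)-3,5-dioxoheptanoyl]-5-(3-methylbut-2-en-1-yl)-1,3-dioxolan-4-one | [Li+].CC(C)C(/[O-])=C/C(=O)C(CC=C(C)C)(CC=C(C)C)C(=O)[C@@]1(CC=C(C)C)O[C@H](C(C)(C)C)OC1=O | intermediate
16 | (4S)-3,4-dihydroxy-2-(2-methylpropanoyl)-4,6,6-tris(3-methylbut-2-en-1-yl)cyclohex-2-ene-1,5-dione (4-hydroxycolupulone) | CC(C)=CCC1(CC=C(C)C)C(=O)C(C(=O)C(C)C)=C(O)[C@@](O)(CC=C(C)C)C1=O | target

**Count**

Total steps: 7. Longest linear sequence: 4 steps (1→3→5→7→16, or 8→9→11→13→16).

**Steps most likely to fail**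

1. Step 7. The fully substituted enolate may acylate the lactone carbonyl next to the quaternary carbon too slowly and self-condense on warming. It may also add in conjugate fashion at C6, acylate on oxygen, or close through oxygen instead of carbon. Prolonged contact of the product with base could trigger acyloin ring contraction.
Fallback, by known chemistry, from 2 back to 16: Friedel–Crafts acylation of phloroglucinol with 2 (AlCl3, nitrobenzene) should give 2-methyl-1-(2,4,6-trihydroxyphenyl)propan-1-one (phlorisobutyrophenone) F1. Exhaustive dearomatizing C-prenylation with prenyl bromide (NaOMe, MeOH, 0 °C) should give colupulone F2. Its potassium enolate (KN(SiMe3)2, THF, –78 °C) would then be hydroxylated at the ring carbon bearing the single prenyl group with an enantiopure (camphorsulfonyl)oxaziridine (Davis enolate hydroxylation) to reach 16. The stereocenter then rests on reagent control; the enantiomer of the oxaziridine would be chosen after the sense of induction is established, and the enantiomeric purity raised by crystallization or chiral chromatography if needed.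

2. Step 3. Attack on the π-prenyl complex may leak to the substituted terminus (reverse-prenyl groups), and the second alkylation, which creates the quaternary carbon, may stall at the mono-C- or O-prenyl stage.
Fallback from 5 back to 7: double allylation with allyl acetate (Pd(PPh3)4, Et3N, THF), where the symmetrical π-allyl unit removes the regiochemical question, should give 3,3-diallyl-6-isopropyl-2H-pyran-2,4(3H)-dione F3. Twofold cross metathesis with 12 (second-generation Grubbs catalyst RuCl2(=CHPh)(PCy3)(H2IMes), CH2Cl2, 40 °C) would then convert both allyl groups into prenyl groups and deliver 7.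

3. Step 5. Thermodynamic acetalization may give poor cis/trans selectivity, and incomplete separation of the oily diastereomers would erode the enantiomeric purity of everything downstream, since the trans isomer leads to the mirror-image enolate.
Fallback from 9 back to 11: silylation of both acidic positions (Me3SiCl, Et3N, CH2Cl2) should give trimethylsilyl (S)-2-(trimethylsilyloxy)pent-4-enoate F4. Reaction of F4 with 10 under catalysis by Me3SiOSO2CF3 in CH2Cl2 at –78 °C (kinetically controlled acetalization) is expected to give the cis dioxolanone 11 with high selectivity.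

**Further compounds**

F1 | step 7 | 2-methyl-1-(2,4,6-trihydroxyphenyl)propan-1-one (phlorisobutyrophenone) | CC(C)C(=O)c1c(O)cc(O)cc1O
F2 | step 7 | colupulone | CC(C)C(=O)C1=C(O)C(CC=C(C)C)=C(O)C(CC=C(C)C)(CC=C(C)C)C1=O
F3 | step 3 | 3,3-diallyl-6-isopropyl-2H-pyran-2,4(3H)-dione | CC(C)C1=CC(=O)C(CC=C)(CC=C)C(=O)O1
F4 | step 5 | trimethylsilyl (S)-2-(trimethylsilyloxy)pent-4-enoate | C=CC[C@H](O[Si](C)(C)C)C(=O)O[Si](C)(C)C
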